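**Plan**
1. Numbering (drimane): ring A = C1, C2, C3(OH), C4(CH3, CH2OH), C5, C10(CH3). Ring B = C5, C6, C7=C8(CH3), C9, C10. C9 carries C11H2–O–coumarin.
2. Cuts: C4–C5 and C9–C10 together, so both carbocycles unfold to one chain. Next C11–O (Mitsunobu), then C6–C7 (sulfone carbanion of a C5 unit plus geranyl bromide).
3. Enabling feature: the O on C3 sits beside the fully substituted C4 that bears CH2OH, which is the print of a 2,3-epoxy alcohol opened at its tertiary carbon. H5 anti to CH3-10 and the equatorial C11 are the prints of two E alkenes. C7=C8 lies next to the last radical centre C8, so a PhSO2 group parked on C7 can leave there and fix the alkene.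
4. Forward: the coumarin bicycle is bought. The chain is joined (C5 + C10), etherified, oxidised at its terminal E-methyl, epoxidised and silylated. One Cp2TiCl radical cascade then closes ring A and ring B in a single operation, and no ring is closed after it. Desilylation ends the route.
5. Stereochemistry: C3 comes from Sharpless epoxidation with D-(−)-diethyl tartrate. C4, C5, C10 and C9 are relayed from C3 through an all-chair fold and the E geometries. Target = (3R,4S,5S,9R,10R).

Key step: step 10

Remark: compounds 8 and 10–13 are carried as mixtures of both configurations at the sulfonyl-bearing carbon (future C7); this centre becomes sp2 in step 10, so their SMILES leave it open.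

**Step 1**
Reactants: 1 prenyl acetate (3-methylbut-2-enyl acetate)
Product: 2 (E)-4-hydroxy-3-methylbut-2-enyl acetate
Conditions: SeO2 (0.3 equiv), t-BuOOH (2 equiv), CH2Cl2, 0 °C to rt
Reagents that add atoms: tert-butyl hydroperoxide, CC(C)(C)OO (source of the O atom, passed on by SeO2, O=[Se]=O)
Why: Riley allylic oxidation (ene reaction, then [2,3]-sigmatropic shift of the allylseleninic acid) should hydroxylate the methyl group trans to the chain and so give the E-allylic alcohol, the acetate being inert.

**Step 2**
Reactants: 2 (E)-4-hydroxy-3-methylbut-2-enyl acetate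
Product: 3 (E)-4-bromo-3-methylbut-2-enyl acetate
Conditions: CBr4, PPh3, CH2Cl2, 0 °C
Reagents that add atoms: tetrabromomethane, BrC(Br)(Br)Br
Why: The Appel reaction turns the primary allylic alcohol into the bromide by SN2 displacement of the oxyphosphonium ion under neutral conditions, which leaves the acetate and the E geometry untouched.

**Step 3**
Reactants: 3 (E)-4-bromo-3-methylbut-2-enyl acetate
Product: 4 (E)-3-methyl-4-(phenylsulfonyl)but-2-enyl acetate
Conditions: PhSO2Na, DMF, rt
Reagents that add atoms: sodium benzenesulfinate, [Na+].[O-]S(=O)c1ccccc1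
Why: The soft sulfur end of the ambident sulfinate displaces the primary allylic bromide (SN2 S-alkylation), the standard entry to allylic sulfones, and the allylic acetate does not ionise without a palladium catalyst.

**Step 4**
Reactants: 4 (E)-3-methyl-4-(phenylsulfonyl)but-2-enyl acetate
Product: 5 (E)-3-methyl-4-(phenylsulfonyl)but-2-en-1-ol
Conditions: K2CO3 (0.1 equiv), MeOH, 0 °C
Reagents that add atoms: none
Why: Carbonate-catalysed transesterification with methanol removes the acetate far faster than the weak base can deprotonate the sulfone, so vinylogous elimination of acetate should not intervene.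

**Step 5**
Reactants: 5 (E)-3-methyl-4-(phenylsulfonyl)but-2-en-1-ol, 6 geranyl bromide
Product: 8 (2E,6E)-3,7,11-trimethyl-4-(phenylsulfonyl)dodeca-2,6,10-trien-1-ol, via dilithiated sulfone 7 (not isolated)
Conditions: n-BuLi (2.1 equiv), THF–DMPU, −78 °C; then 6, −78 to −40 °C; then H2O
Reagents that add atoms: none
Why: Alkylation of an allylic sulfone carbanion with an allylic bromide (Biellmann-type sulfone coupling) takes place α to sulfur with retention of both alkene geometries; the alkoxide of the dianion is no leaving group, which shuts off 1,4-elimination, and it is far less nucleophilic than the carbanion; the new stereocentre (future C7) is left unsettled because step 10 erases it.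

**Step 6**
Reactants: 8 (2E,6E)-3,7,11-trimethyl-4-(phenylsulfonyl)dodeca-2,6,10-trien-1-ol, 9 umbelliferone (7-hydroxycoumarin)
Product: 10 7-{[(2E,6E)-3,7,11-trimethyl-4-(phenylsulfonyl)dodeca-2,6,10-trien-1-yl]oxy}chromen-2-one
Conditions: PPh3, DIAD, THF, 0 °C to rt
Reagents that add atoms: none
Why: Mitsunobu etherification of an unhindered primary allylic alcohol with an acidic phenol proceeds by SN2 attack on the oxyphosphonium ion under essentially neutral conditions, which the acidic C–H next to the sulfone tolerates.

**Step 7**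
Reactants: 10 7-{[(2E,6E)-3,7,11-trimethyl-4-(phenylsulfonyl)dodeca-2,6,10-trien-1-yl]oxy}chromen-2-one
Product: 11 7-{[(2E,6E,10E)-12-hydroxy-3,7,11-trimethyl-4-(phenylsulfonyl)dodeca-2,6,10-trien-1-yl]oxy}chromen-2-one
Conditions: SeO2 (0.3 equiv), t-BuOOH (2 equiv), CH2Cl2, 0 °C, stopped at partial conversion, 10 recycled
Reagents that add atoms: tert-butyl hydroperoxide, CC(C)(C)OO (source of the O atom, passed on by SeO2, O=[Se]=O)
Why: Riley allylic oxidation is fastest at the terminal isopropylidene group, the most electron-rich and least hindered of the three alkenes (C2=C3 of the chain is deactivated by the flanking sulfonyl and aryloxy groups), and it again delivers the E-allylic alcohol, which places CH2OH trans to the chain.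

**Step 8**
Reactants: 11 7-{[(2E,6E,10E)-12-hydroxy-3,7,11-trimethyl-4-(phenylsulfonyl)dodeca-2,6,10-trien-1-yl]oxy}chromen-2-one
Product: 12 7-{[(2E,6E)-9-[(2R,3R)-3-(hydroxymethyl)-3-methyloxiran-2-yl]-3,7-dimethyl-4-(phenylsulfonyl)nona-2,6-dien-1-yl]oxy}chromen-2-one
Conditions: Ti(OiPr)4 (0.1 equiv), D-(−)-diethyl tartrate (0.12 equiv), t-BuOOH (2 equiv, decane), 4 Å MS, CH2Cl2, −20 °C
Reagents that add atoms: tert-butyl hydroperoxide, CC(C)(C)OO
Why: Sharpless asymmetric epoxidation acts only on the alkene that carries the allylic hydroxyl group, and with D-(−)-diethyl tartrate an E-2-methylalk-2-en-1-ol should give the (2R,3R)-epoxy alcohol, which sets the future C3 as R (reagent control, indifferent to the remote sulfone centre).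

**Step 9**
Reactants: 12 the (2R,3R)-epoxy alcohol
Product: 13 tert-butyldiphenylsilyl ether of 12
Conditions: TBDPSCl, imidazole, DMF, 0 °C to rt
Reagents that add atoms: tert-butyl(chloro)diphenylsilane, CC(C)(C)[Si](Cl)(c1ccccc1)c1ccccc1
Why: Standard silylation of the primary alcohol masks the hydroxyl group, which would otherwise bind trivalent titanium and deliver hydrogen or be eliminated, and it supplies the bulk that steers C4 in step 10.

**Step 10**
Reactants: 13 tert-butyldiphenylsilyl ether of 12
Product: 14 O-TBDPS ether of the target, (3R,4S,5S,9R,10R): trans-decalin with C7=C8; 3-OH, 4-CH2OTBDPS and C11H2O–coumarin equatorial; CH3 on C4 and CH3 on C10 axial on the same face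
Conditions: Cp2TiCl2 (2.5 equiv), Mn dust (8 equiv), degassed THF, rt, slow addition of 13; then 1 M HCl
Reagents that add atoms: none
Why: Proposed new method: Cp2TiCl (trivalent titanium) opens the C3–C4 epoxide homolytically at its more substituted carbon (Nugent–RajanBabu opening) to the tertiary C4 radical, which closes ring A by 6-endo-trig attack on C5; the tertiary C10 radical so formed closes ring B by 6-endo-trig attack on C9, and the C8 radical expels PhSO2• from C7 by β-scission, which writes the alkene at C7=C8 and nowhere else, the sulfonyl radical being reduced to sulfinate by a second Cp2TiCl. The closest known reaction types are the titanocene-mediated epoxypolyene cascade (which ends in an exocyclic C8 methylene) and radical addition–fragmentation on allylic sulfones, also known for epoxide-derived titanoxy radicals; new is their union, with scission of an endocyclic C–S bond as the end of a cascade. C3 keeps the Sharpless configuration because its C–O bond is never broken, and its bulky OTiCp2Cl group sits equatorial in an all-chair fold, which decides the face of C5=C10 that is attacked. The E geometry of C5=C10 gives the trans fusion (H5 anti to CH3 on C10), the E geometry of C8=C9 puts C11 equatorial at C9, and at the planar C4 radical the larger CH2OTBDPS group takes the equatorial site, away from the 1,3-diaxial contact with the C10 methyl group, leaving CH3 axial. The step needs 6-endo over 5-exo closure, secured by the methyl groups on C10 and C8 that block the inner alkene carbons and make the new radicals tertiary, and it needs scission faster than hydrogen loss from C12, secured by the weak C–S bond β to the radical and by the slow capture of tertiary radicals by Cp2TiCl. Both C7 epimers converge because C7 becomes sp2.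

**Step 11**
Reactants: 14 O-TBDPS ether of the target
Product: 15 target, 7-{[(1R,4aS,5S,6R,8aR)-6-hydroxy-5-(hydroxymethyl)-2,5,8a-trimethyl-1,4,4a,5,6,7,8,8a-octahydronaphthalen-1-yl]methoxy}chromen-2-one
Conditions: TBAF (1.5 equiv), AcOH (1.5 equiv), THF, 0 °C to rt
Reagents that add atoms: none
Why: Fluoride cleaves the Si–O bond of the neopentyl-type silyl ether, and buffering with acetic acid keeps the medium too weakly basic to open the coumarin lactone; no stereocentre is touched.

**Compound list**
1 | prenyl acetate | CC(C)=CCOC(C)=O | starting material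
2 | (E)-4-hydroxy-3-methylbut-2-enyl acetate | CC(=O)OC/C=C(\C)CO | intermediate
3 | (E)-4-bromo-3-methylbut-2-enyl acetate | CC(=O)OC/C=C(\C)CBr | intermediate
4 | (E)-3-methyl-4-(phenylsulfonyl)but-2-enyl acetate | CC(=O)OC/C=C(\C)CS(=O)(=O)c1ccccc1 | intermediate
5 | (E)-3-methyl-4-(phenylsulfonyl)but-2-en-1-ol | OC/C=C(\C)CS(=O)(=O)c1ccccc1 | intermediate
6 | geranyl bromide | CC(C)=CCC/C(C)=C/CBr | starting material
7 | dilithiated sulfone (O,C-dianion of 5) | [Li+].[Li+].[O-]C/C=C(\C)[CH-]S(=O)(=O)c1ccccc1 | intermediate
8 | (2E,6E)-3,7,11-trimethyl-4-(phenylsulfonyl)dodeca-2,6,10-trien-1-ol | OC/C=C(\C)C(C/C=C(\C)CCC=C(C)C)S(=O)(=O)c1ccccc1 | intermediate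
9 | umbelliferone | O=c1ccc2ccc(O)cc2o1 | starting material
10 | 4'-(phenylsulfonyl)farnesyl umbelliferyl ether | O=c1ccc2ccc(OC/C=C(\C)C(C/C=C(\C)CCC=C(C)C)S(=O)(=O)c3ccccc3)cc2o1 | intermediate
11 | (10'E)-12'-hydroxy derivative of 10 | O=c1ccc2ccc(OC/C=C(\C)C(C/C=C(\C)CC/C=C(\C)CO)S(=O)(=O)c3ccccc3)cc2o1 | intermediate
12 | (10'R,11'R)-epoxy alcohol | O=c1ccc2ccc(OC/C=C(\C)C(C/C=C(\C)CC[C@H]3O[C@]3(C)CO)S(=O)(=O)c3ccccc3)cc2o1 | intermediate
13 | TBDPS ether of 12 | O=c1ccc2ccc(OC/C=C(\C)C(C/C=C(\C)CC[C@H]3O[C@]3(C)CO[Si](c3ccccc3)(c3ccccc3)C(C)(C)C)S(=O)(=O)c3ccccc3)cc2o1 | intermediate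
14 | O-TBDPS ether of the target | CC1=CC[C@@H]2[C@@](C)(CO[Si](c3ccccc3)(c3ccccc3)C(C)(C)C)[C@H](O)CC[C@@]2(C)[C@@H]1COc1ccc2ccc(=O)oc2c1 | intermediate
15 | target CNP0298598.3 | CC1=CC[C@@H]2[C@@](C)(CO)[C@H](O)CC[C@@]2(C)[C@@H]1COc1ccc2ccc(=O)oc2c1 | target

**Total step count:** 11. **Longest linear sequence:** 11 (1 to 15).

**Steps most likely to fail**

*Step 10.*
- What may go wrong: slow C–S scission in the epimer whose sulfonyl group lies equatorial, so that hydrogen loss from C12 competes. Poor facial selectivity at the planar C4 radical is a second risk, and capture of radicals by the coumarin alkene a third.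
- The fallback uses known chemistry only, sets out from umbelliferone 9 and comes back at 14.
- Mitsunobu etherification of 9 with commercial (2E,6E)-farnesol (PPh3, DIAD, THF) gives umbelliprenin F1.
- SeO2/t-BuOOH gives the terminal E-allylic alcohol F2.
- Sharpless epoxidation with Ti(OiPr)4, D-(−)-diethyl tartrate and t-BuOOH gives the epoxy alcohol F3, and TBDPSCl/imidazole gives the silyl ether F4.
- The established Cp2TiCl cascade (Cp2TiCl2, Mn, THF, rt) gives the exocyclic-methylene decalin F5.
- A cobalt-hydride hydrogen-atom-transfer isomerisation then moves the alkene into the ring, on the less hindered C7 side, to give 14. Conditions: catalytic [N,N'-bis(3,5-di-tert-butylsalicylidene)-1,2-cyclohexanediaminato]cobalt chloride, PhSiH3, benzene, rt.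

*Step 7.*
- What may go wrong: competing oxidation at the allylic positions of the central alkene, over-oxidation to the enal, and low conversion on an advanced intermediate.
- The fallback builds the oxidised and epoxidised terminus on the C10 electrophile before the coupling. It sets out from 5 (as dianion 7) and comes back at 13.
- Commercial geranyl acetate is oxidised (SeO2, t-BuOOH) to 8-hydroxygeranyl acetate F6.
- F6 is epoxidised (Ti(OiPr)4, D-(−)-diethyl tartrate, t-BuOOH) to the epoxy alcohol F7 and silylated (TBDPSCl, imidazole) to the silyl ether F8.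
- F8 is deacetylated (K2CO3, MeOH) to the allylic alcohol F9.
- F9 is taken through the mesylate F10 (MsCl, Et3N, CH2Cl2, −40 °C) to the allylic bromide F11 (LiBr, THF).
- F11 alkylates dianion 7 at −78 °C to give the epoxy hydroxy sulfone F12, and Mitsunobu etherification of F12 with 9 gives 13.

*Step 5.*
- What may go wrong: O-alkylation of the alkoxide, proton transfer followed by double alkylation, and erosion of the alkene geometry in the dianion.
- The fallback replaces the dianion by a protected monoanion. It sets out from 5 and comes back at 8.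
- Silylation of 5 (TBSCl, imidazole) gives the silyl ether F13.
- Single deprotonation (n-BuLi, THF, −78 °C) and alkylation with 6 give the alkylated silyl ether F14, and TBAF in THF gives 8.

**Further compounds**
F1 | step 10 | umbelliprenin, 7-[(2E,6E)-farnesyloxy]chromen-2-one | O=c1ccc2ccc(OC/C=C(\C)CC/C=C(\C)CCC=C(C)C)cc2o1
F2 | step 10 | (10'E)-12'-hydroxyumbelliprenin | O=c1ccc2ccc(OC/C=C(\C)CC/C=C(\C)CC/C=C(\C)CO)cc2o1
F3 | step 10 | (10'R,11'R)-10',11'-epoxy-12'-hydroxyumbelliprenin | O=c1ccc2ccc(OC/C=C(\C)CC/C=C(\C)CC[C@H]3O[C@]3(C)CO)cc2o1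
F4 | step 10 | TBDPS ether of F3 | O=c1ccc2ccc(OC/C=C(\C)CC/C=C(\C)CC[C@H]3O[C@]3(C)CO[Si](c3ccccc3)(c3ccccc3)C(C)(C)C)cc2o1
F5 | step 10 | C8(12)-exocyclic alkene isomer of 14 | C=C1CC[C@@H]2[C@@](C)(CO[Si](c3ccccc3)(c3ccccc3)C(C)(C)C)[C@H](O)CC[C@@]2(C)[C@@H]1COc1ccc2ccc(=O)oc2c1
F6 | step 7 | (2E,6E)-8-hydroxy-3,7-dimethylocta-2,6-dienyl acetate | CC(=O)OC/C=C(\C)CC/C=C(\C)CO
F7 | step 7 | (6R,7R)-6,7-epoxy-8-hydroxygeranyl acetate | CC(=O)OC/C=C(\C)CC[C@H]1O[C@]1(C)CO
F8 | step 7 | TBDPS ether of F7 | CC(=O)OC/C=C(\C)CC[C@H]1O[C@]1(C)CO[Si](c1ccccc1)(c1ccccc1)C(C)(C)C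
F9 | step 7 | (6R,7R)-6,7-epoxy-8-(TBDPS-oxy)geraniol | OC/C=C(\C)CC[C@H]1O[C@]1(C)CO[Si](c1ccccc1)(c1ccccc1)C(C)(C)C
F10 | step 7 | mesylate of F9 | CS(=O)(=O)OC/C=C(\C)CC[C@H]1O[C@]1(C)CO[Si](c1ccccc1)(c1ccccc1)C(C)(C)C
F11 | step 7 | (6R,7R)-6,7-epoxy-8-(TBDPS-oxy)geranyl bromide | BrC/C=C(\C)CC[C@H]1O[C@]1(C)CO[Si](c1ccccc1)(c1ccccc1)C(C)(C)C
F12 | step 7 | epoxy hydroxy sulfone (13 with OH in place of the coumarinyloxy group) | OC/C=C(\C)C(C/C=C(\C)CC[C@H]1O[C@]1(C)CO[Si](c1ccccc1)(c1ccccc1)C(C)(C)C)S(=O)(=O)c1ccccc1
F13 | step 5 | TBS ether of 5 | CC(C)(C)[Si](C)(C)OC/C=C(\C)CS(=O)(=O)c1ccccc1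
F14 | step 5 | TBS ether of 8 | CC(C)(C)[Si](C)(C)OC/C=C(\C)C(C/C=C(\C)CCC=C(C)C)S(=O)(=O)c1ccccc1
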